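## Analysis of the target

Numbering used throughout: C1–C3 are the isopropenyl carbons on C4; the large ring runs C4, C5, C6, C7, C8, C9, C10, C11, C13, C14, C15, C16, C18, C19 and back to C4; C12 is the ester carbonyl on C11, C17 the methyl on C16, C20 the lactone carbonyl on C7.

Target 29 is a 14-membered carbocycle that shares C7–C8–C9 with an α-alkylidene γ-butyrolactone (C20 carbonyl, ring oxygen on C9); the exocyclic E alkene C6=C7 is part of the large ring. It has five stereocentres: C4 (R), C9 (S), C11 (S) and the cis-fused trisubstituted epoxide C16 (S)/C18 (S). C4, C9 and the C11–C18 segment are separated by methylene or sp2 carbons, so none can set another by short-range induction. C12, C13 and C15 form a β,δ-diketo ester: C14–H2 and C11–H are acidic, C11 is configurationally labile once C13 is a ketone, and the enoate carbon C6 lies six atoms from C11. The C9 oxygen could also close a five-membered lactone onto C12 instead of C20, so alkoxide bases are dangerous once both carbonyls are present. The difficulty is to close a 14-membered ring and set the epoxide against remote centres while the tricarbonyl array is revealed only late and without base. The strategy rests on one feature: the C15 ketone adjoins the fully substituted epoxide carbon C16. Taken back to a C15 carbinol and a Z C16=C18 alkene, the C15–C16 bond is that of an allylic alcohol, which an alkenyl metal at C16 and an aldehyde at C15 can form, and the same hydroxyl can direct the epoxidation before it is oxidised.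

## Retrosynthetic reasoning

**29 back to 26 (oxidation levels).** The two ketones are removed first. 29 comes from hydroxy ketone 28 by oxidation at C13, 28 from silyl ether 27, and 27 from epoxy alcohol 26 by oxidation at C15. No C–C bond is cut; the gain is that the acidic tricarbonyl array exists only in the last step. C15 is oxidised before the C13 silyl ether is removed, so that a free C13 hydroxyl never faces an epoxide flanked by a carbinol.

**26 to 25 (epoxide C–O bonds).** The epoxide is taken back to the Z alkene C16=C18 of allylic alcohol 25. The alkene geometry gives the cis relation of C15 and C19 on the oxirane, and the C15 hydroxyl has to deliver the oxygen to one face. This is why the epoxide is not carried through the synthesis: made late, it needs no separate asymmetric step.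

**25 to 23 (C15–C16, the ring-closing bond).** The macrocycle is opened between the carbinol carbon and the alkene carbon, giving aldehyde and Z-alkenyl iodide 23. The cut is made here and not at C10–C11 or C13–C14 because only here is the bond formed by a carbonyl addition that needs no base, and because its product is exactly the directing group needed for the epoxide. The forward reaction must close the ring through alkenylchromium 24 with retention of the Z geometry and must leave the ester, lactone and enoate alone.

**23 to 17 and 7 (C6=C7).** After adjustment at C15 (alcohol 22, silyl ether 21), the alkylidene lactone is cut at its double bond into lactone 17 and aldehyde 7, through aldol adduct 19. This is the most convergent cut: it divides the chain into a C4–C6/C16–C19 piece and a C7–C15 piece of similar size. The forward aldol–elimination has to enolise the lactone in preference to the C12 ester and has to give the E alkene.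

**17 to 12 and 13 (C11–C13).** C11 must be set absolutely, since C9 is too far away to control it. Alkylating a β-keto ester at C11 would leave that centre uncontrolled and epimerisable and would still require a one-carbon extension at C14. Instead the C11–C13 bond is cut as an aldol between thioimide 12 and aldehyde 13, which brings C13–C15 in one piece and fixes C11 through the auxiliary (adduct 15, ester 16). C13 is oxidised at the end, so its configuration only has to be uniform.

**12 to 8 (C10–C11).** The acyl chain of 12 is that of acid 11, which is lactone 8 lengthened by two carbons. The C10–C11 bond is cut as an alkene in enoate 10, made from 8 through aldehyde 9. C9 then comes from the chiral pool, and the poor electrophilicity of a C10 halide next to the lactone oxygen is avoided.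

**7 to 1 and 2 (C16=C18, then C4–C2).** Aldehyde 7 is traced to Weinreb amide 6, and the Z iodide to aldehyde 5 by an iodo-Wittig olefination. Aldehyde 5 comes from hydroxy amide 4, the ring-opened form of lactone 3, in which the two two-carbon arms at C4 differ in oxidation level. Reduction of both ends is avoided, because it would make the arms identical and erase C4. Lactone 3 is cut at C4–C2 into unsaturated lactone 1 and boronate 2, so C4 is set by a catalytic asymmetric conjugate addition.

## Alternatives that were turned down

**Alternative 1:** Here the C8–C9 bond inside the lactone would be made by an Ireland–Claisen rearrangement. A silyl ketene acetal formed at a glycolate carbonyl (C10) with KN(SiMe3)2 and Me3SiCl would rearrange through C9, C10, O, C6, C7, C8, contracting a seven-membered ring with two ester links to the five-membered lactone of acid A1.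
- For it: one step makes C9, the lactone and the C6=C7 alkene, and the alkene geometry follows from a cyclic transition state. On this point it is stronger than the chosen route, whose E geometry rests on an elimination.
- Against it: A1 is still open with respect to the 14-membered ring. Its C10 carboxyl must be reduced and joined to C11, and the ring closure remains unsolved. The seven-membered ring forces a boat-like transition state, so the transfer from C6 to C9 is hard to predict. An extra stereocentre at C6 has to be made only to be destroyed, and an α-methylene ester is exposed to a strong amide base.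
- Comparison: the chosen route takes C9 from lactone 8 at no cost in steps and spends its risk on the ring closure itself.

**Alternative 2:** The ring would be closed by an intramolecular cycloaddition of a nitrile oxide at C13 (from the aldoxime with NaOCl) to a terminal alkyne C14≡C15, forming C13–C14 and O–C15 and giving isoxazolophane A2; the isoxazole stands for the 1,3-diketone.
- For it: the diketone stays masked in a robust heteroaromatic ring until the end, and no C15 stereocentre arises. On both points it is stronger than the chosen route, which carries two carbinols and ends with oxidations next to acidic C–H bonds.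
- Against it: the epoxide must already be present on an acyclic alkyne-bearing fragment with quaternary C16, which needs its own asymmetric synthesis. The nitrile oxide and the hypochlorite meet the isopropenyl group, a good dipolarophile. C11, α to the oxime and the ester, is as labile as in 29. Unmasking needs N–O reduction (Mo(CO)6, SmI2 or hydrogenolysis) next to an α-keto epoxide and two reducible alkenes, and then hydrolysis of a vinylogous amide.
- Comparison: the chosen route has no reductive unmasking and lets the ring-closing step itself provide the group that controls the epoxide.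

**Alternative 3:** The ring would be closed at C10–C11 by C-alkylation of the β-keto ester enolate (Cs2CO3, dimethylformamide, high dilution) with a C10 iodide, giving macrocycle A3.
- For it: the reagents are simple, no stoichiometric chromium is used, and C11 would settle thermodynamically, which saves the auxiliary steps of the chosen route. On step economy it is stronger.
- Against it: C10 is a primary carbon next to the lactone carbinol C9, hindered and deactivated, so displacement would be slow and elimination competes. The enolate is ambident and can close through oxygen. The same enolate lies six atoms from the enoate carbon C6, so a six-membered Michael closure competes with the 14-membered alkylation. The epoxide and the C15 silyl ether must be set beforehand on an open chain.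
- Comparison: the chosen route forms the ring bond with a non-basic organochromium reagent, so C11–H and the alkylidene lactone are not activated.

Key step: step 16

Remark: in step 1 the sense of induction is assigned by analogy with aryl additions to cyclic enones and enoates; if the other enantiomer forms, (R)-BINAP is used and nothing else changes.
Remark: C11 of 29 lies between the ester and the C13 ketone and is configurationally labile; the route delivers it as 11S and keeps everything after step 9 free of strong base at that centre.

## Route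

Step 1
Reactants: 1 5,6-dihydro-2H-pyran-2-one; 2 isopropenylboronic acid pinacol ester
Product: 3 (S)-4-(prop-1-en-2-yl)tetrahydro-2H-pyran-2-one
Conditions: [RhCl(cod)]2 (cat.), (S)-BINAP, aq. K3PO4, 1,4-dioxane, 50 °C; dilute HCl work-up
Reagents that add atoms: none
Why: Hayashi–Miyaura asymmetric 1,4-addition: the isopropenyl group passes from boron to monovalent rhodium, adds to one face of the cyclic enoate held in the BINAP pocket, and the rhodium oxa-π-allyl is protonated by water; this sets C4. The acidic work-up recloses any lactone opened by the aqueous base.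

Step 2
Reactants: 3 (S)-4-(prop-1-en-2-yl)tetrahydro-2H-pyran-2-one
Product: 4 (S)-5-hydroxy-N-methoxy-N-methyl-3-(prop-1-en-2-yl)pentanamide
Conditions: MeNH(OMe)·HCl, iPrMgCl, THF, −20 → 0 °C
Reagents that add atoms: N,O-dimethylhydroxylamine hydrochloride, CNOC.Cl
Why: Weinreb aminolysis of a lactone by the chloromagnesium amide; the ring opens at the acyl carbon, so the C5–C6 arm becomes an amide and the C19–C18 arm a free alcohol, and the two arms at C4 stay different without a protecting group.

Step 3
Reactants: 4 (S)-5-hydroxy-N-methoxy-N-methyl-3-(prop-1-en-2-yl)pentanamide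
Product: 5 (S)-N-methoxy-N-methyl-5-oxo-3-(prop-1-en-2-yl)pentanamide
Conditions: Dess–Martin periodinane, pyridine, CH2Cl2, 0 °C → rt
Reagents that add atoms: none
Why: Dess–Martin oxidation of the primary alcohol to the C18 aldehyde; it is run at once because δ-hydroxy Weinreb amides slowly relactonise, and C4 (β to the aldehyde) cannot epimerise.

Step 4
Reactants: 5 (S)-N-methoxy-N-methyl-5-oxo-3-(prop-1-en-2-yl)pentanamide
Product: 6 (S,Z)-6-iodo-N-methoxy-N-methyl-3-(prop-1-en-2-yl)hept-5-enamide
Conditions: EtPPh3I, n-BuLi, THF; I2, −78 °C; NaN(SiMe3)2, −78 → −20 °C; then 5, −78 °C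
Reagents that add atoms: ethyltriphenylphosphonium iodide, CC[P+](c1ccccc1)(c1ccccc1)c1ccccc1.[I-]; iodine, II
Why: Stork–Zhao-type Wittig olefination with the α-iodoethylidene ylide; the methyl homologue of the iodomethylene reagent is required because C16 carries C17. Kinetic cis-oxaphosphetane formation by the non-stabilised ylide places iodine cis to the chain and gives the Z iodide; the Weinreb amide does not react with the ylide at −78 °C.

Step 5
Reactants: 6 (S,Z)-6-iodo-N-methoxy-N-methyl-3-(prop-1-en-2-yl)hept-5-enamide
Product: 7 (S,Z)-6-iodo-3-(prop-1-en-2-yl)hept-5-enal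
Conditions: iBu2AlH, THF, −78 °C; aq. Rochelle salt
Reagents that add atoms: none
Why: Weinreb amide reduction stops at the chelated aluminium hemiaminal, which gives the C6 aldehyde on work-up; the alkenyl iodide and the isopropenyl group are inert at −78 °C.

Step 6
Reactants: 8 (R)-5-(hydroxymethyl)dihydrofuran-2(3H)-one
Product: 10 benzyl (E)-3-[(R)-5-oxotetrahydrofuran-2-yl]acrylate, via (R)-5-oxotetrahydrofuran-2-carbaldehyde 9 (not isolated)
Conditions: Dess–Martin periodinane, CH2Cl2, rt; then Ph3P=CHCO2Bn, rt
Reagents that add atoms: benzyl (triphenylphosphoranylidene)acetate, O=C(C=P(c1ccccc1)(c1ccccc1)c1ccccc1)OCc1ccccc1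
Why: Dess–Martin oxidation followed in the same flask by Wittig olefination with a stabilised ylide, which adds C11 and C12; the water-soluble, epimerisable α-acyloxy aldehyde 9 is trapped by the non-basic ylide, so C9 is kept.

Step 7
Reactants: 10 benzyl (E)-3-[(R)-5-oxotetrahydrofuran-2-yl]acrylate
Product: 11 3-[(S)-5-oxotetrahydrofuran-2-yl]propanoic acid
Conditions: H2 (1 atm), 10% Pd/C, EtOAc, rt
Reagents that add atoms: none
Why: Catalytic hydrogenation saturates the electron-poor alkene and hydrogenolyses the benzyl ester in one operation. No hydrolysis is used, because 11 is the mono-lactone of a symmetric 4-hydroxy diacid and aqueous base would open it and erase C9.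

Step 8
Reactants: 11 3-[(S)-5-oxotetrahydrofuran-2-yl]propanoic acid
Product: 12 (S)-5-{3-[(S)-4-benzyl-2-thioxothiazolidin-3-yl]-3-oxopropyl}dihydrofuran-2(3H)-one
Conditions: (S)-4-benzylthiazolidine-2-thione, EDC·HCl, DMAP (cat.), CH2Cl2, 0 °C → rt
Reagents that add atoms: (S)-4-benzyl-1,3-thiazolidine-2-thione, S=C1N[C@@H](Cc2ccccc2)CS1
Why: Carbodiimide coupling with DMAP catalysis acylates the auxiliary nitrogen under neutral conditions that leave the lactone closed.

Step 9
Reactants: 12 (S)-5-{3-[(S)-4-benzyl-2-thioxothiazolidin-3-yl]-3-oxopropyl}dihydrofuran-2(3H)-one; 13 3-[(tert-butyldimethylsilyl)oxy]propanal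
Product: 15 (R)-5-{(2S,3R)-2-[(S)-4-benzyl-2-thioxothiazolidine-3-carbonyl]-5-[(tert-butyldimethylsilyl)oxy]-3-hydroxypentyl}dihydrofuran-2(3H)-one, via chlorotitanium enolate 14 (not isolated)
Conditions: TiCl4 (1.05 equiv), iPr2NEt (1.1 equiv), N-methyl-2-pyrrolidinone (1 equiv), CH2Cl2, 0 °C; then 13, −78 → 0 °C
Reagents that add atoms: none
Why: Titanium-mediated thiazolidinethione aldol (Crimmins variant) run in the Evans-syn mode: soft enolisation gives only the Z chlorotitanium enolate of the thioimide, the lactone being far less acidic. With the pyrrolidinone on titanium, the aldehyde reacts through a non-chelated Zimmerman–Traxler chair on the face away from the benzyl group, which sets C11 (S) and, syn to it, C13 (R).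

Step 10
Reactants: 15 (R)-5-{(2S,3R)-2-[(S)-4-benzyl-2-thioxothiazolidine-3-carbonyl]-5-[(tert-butyldimethylsilyl)oxy]-3-hydroxypentyl}dihydrofuran-2(3H)-one
Product: 16 methyl (2S,3R)-5-[(tert-butyldimethylsilyl)oxy]-3-hydroxy-2-{[(R)-5-oxotetrahydrofuran-2-yl]methyl}pentanoate
Conditions: MeOH, imidazole, CH2Cl2, rt
Reagents that add atoms: methanol, CO
Why: The thiazolidinethione is a good acyl-transfer leaving group, so imidazole-catalysed methanolysis gives the C12 methyl ester at room temperature. No alkoxide is used, because methoxide could open the lactone and let the C9 oxygen close onto C12 instead of C20.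

Step 11
Reactants: 16 methyl (2S,3R)-5-[(tert-butyldimethylsilyl)oxy]-3-hydroxy-2-{[(R)-5-oxotetrahydrofuran-2-yl]methyl}pentanoate
Product: 17 methyl (2S,3R)-3,5-bis[(tert-butyldimethylsilyl)oxy]-2-{[(R)-5-oxotetrahydrofuran-2-yl]methyl}pentanoate
Conditions: tBuMe2SiOTf, 2,6-lutidine, CH2Cl2, −78 → 0 °C
Reagents that add atoms: tert-butyldimethylsilyl trifluoromethanesulfonate, CC(C)(C)[Si](C)(C)OS(=O)(=O)C(F)(F)F
Why: Silylation of the secondary C13 hydroxyl with a silyl triflate and a hindered base; the ether blocks retro-aldol cleavage and keeps C13 at the carbinol level until the end.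

Step 12
Reactants: 17 methyl (2S,3R)-3,5-bis[(tert-butyldimethylsilyl)oxy]-2-{[(R)-5-oxotetrahydrofuran-2-yl]methyl}pentanoate; 7 (S,Z)-6-iodo-3-(prop-1-en-2-yl)hept-5-enal
Product: 19 β-hydroxy lactone (C6–C7 aldol adduct; C6/C7 epimer mixture), via lactone lithium enolate 18 (not isolated)
Conditions: LiN(iPr)2 (1.05 equiv), THF, −78 °C, 30 min; 7, −78 °C; AcOH quench at −78 °C
Reagents that add atoms: none
Why: Directed aldol addition of a lactone lithium enolate: the amide base removes a proton from the unhindered, more acidic C7 methylene of the lactone in preference to the tertiary C11–H next to the silyloxy-bearing C13, and the enolate adds to the C6 aldehyde. The new centres C6 and C7 form as mixtures and both disappear in step 13.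

Step 13
Reactants: 19 β-hydroxy lactone (C6–C7 aldol adduct; C6/C7 epimer mixture)
Product: 21 methyl (2S,3R)-3,5-bis[(tert-butyldimethylsilyl)oxy]-2-({(2S,4E)-4-[(3R,5Z)-6-iodo-3-(prop-1-en-2-yl)hept-5-en-1-ylidene]-5-oxotetrahydrofuran-2-yl}methyl)pentanoate, via C6 methanesulfonate 20 (not isolated)
Conditions: MsCl, Et3N, CH2Cl2, 0 °C; then DBU, 0 °C → rt
Reagents that add atoms: none
Why: Mesylation and E1cB elimination; the conjugated E alkylidene lactone, with the C5 chain turned away from the C20 carbonyl, is favoured from both diastereomers of 19, and DBU is too weak a base to touch C11–H.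

Step 14
Reactants: 21 methyl (2S,3R)-3,5-bis[(tert-butyldimethylsilyl)oxy]-2-({(2S,4E)-4-[(3R,5Z)-6-iodo-3-(prop-1-en-2-yl)hept-5-en-1-ylidene]-5-oxotetrahydrofuran-2-yl}methyl)pentanoate
Product: 22 methyl (2S,3R)-3-[(tert-butyldimethylsilyl)oxy]-5-hydroxy-2-({(2S,4E)-4-[(3R,5Z)-6-iodo-3-(prop-1-en-2-yl)hept-5-en-1-ylidene]-5-oxotetrahydrofuran-2-yl}methyl)pentanoate
Conditions: HF·pyridine, pyridine, THF, 0 °C
Reagents that add atoms: none
Why: Fluoride-mediated desilylation; the primary silyl ether at C15 is cleaved faster than the secondary one at C13, which is shielded by the C11 branch.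

Step 15
Reactants: 22 methyl (2S,3R)-3-[(tert-butyldimethylsilyl)oxy]-5-hydroxy-2-({(2S,4E)-4-[(3R,5Z)-6-iodo-3-(prop-1-en-2-yl)hept-5-en-1-ylidene]-5-oxotetrahydrofuran-2-yl}methyl)pentanoate
Product: 23 methyl (2S,3R)-3-[(tert-butyldimethylsilyl)oxy]-5-oxo-2-({(2S,4E)-4-[(3R,5Z)-6-iodo-3-(prop-1-en-2-yl)hept-5-en-1-ylidene]-5-oxotetrahydrofuran-2-yl}methyl)pentanoate
Conditions: Dess–Martin periodinane, pyridine, CH2Cl2, 0 °C → rt
Reagents that add atoms: none
Why: Dess–Martin oxidation gives the β-silyloxy aldehyde under buffered conditions that avoid β-elimination; it is used without storage.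

Step 16
Reactants: 23 methyl (2S,3R)-3-[(tert-butyldimethylsilyl)oxy]-5-oxo-2-({(2S,4E)-4-[(3R,5Z)-6-iodo-3-(prop-1-en-2-yl)hept-5-en-1-ylidene]-5-oxotetrahydrofuran-2-yl}methyl)pentanoate
Product: 25 macrocyclic (15S)-allylic alcohol (C13 silyl ether), via alkenylchromium dichloride 24 (not isolated)
Conditions: CrCl2 (excess), NiCl2 (cat.), degassed DMSO, rt, slow addition of 23 to a final concentration near 0.003 M; aq. sodium serinate work-up
Reagents that add atoms: none
Why: Nozaki–Hiyama–Kishi reaction run as a macrocyclisation: CrCl2 reduces NiCl2 to zerovalent nickel, which inserts into the C16–I bond with retention of the Z geometry, and transmetalation to trivalent chromium gives alkenylchromium 24, which adds to the C15 aldehyde and holds the product as a chromium alkoxide until work-up. The closest known reaction type is the nickel-catalysed, chromium-mediated coupling of alkenyl iodides with aldehydes, which is established for closing medium and large carbocycles. The 14-membered ring closes by a 14-exo-trig addition of C16 to the carbonyl carbon C15, forming the single skeletal bond C15–C16. The new stereocentre C15 is controlled by the substrate alone, through the conformation that C4, C9, C11 and the C13 silyl ether impose on the ring-forming transition state; the 15S carbinol is the one needed, and its predominance is not assured. The step needs chemoselectivity for the aldehyde over the methyl ester, the lactone and the enoate, which the low basicity and carbonyl selectivity of alkenylchromium reagents secure. It needs retention of the alkene geometry, which the configurational stability of alkenylnickel and alkenylchromium species secures. It needs ring closure to outrun dimerisation, which slow addition into dilute excess CrCl2 secures. No base is present, so C11–H, the β-silyloxy aldehyde and the alkylidene lactone are not put at risk.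

Step 17
Reactants: 25 macrocyclic (15S)-allylic alcohol (C13 silyl ether)
Product: 26 macrocyclic (15S,16R,18S)-epoxy alcohol
Conditions: VO(acac)2 (cat.), tBuOOH (decane solution), CH2Cl2, 0 °C → rt
Reagents that add atoms: tert-butyl hydroperoxide, CC(C)(C)OO
Why: Hydroxyl-directed epoxidation: the C15 alkoxide binds pentavalent vanadium, and in the conformer in which C15–H eclipses the C16=C18 bond (least A(1,3) strain with C19) the peroxide oxygen is delivered to the face on which the hydroxyl lies. For the 15S carbinol this gives the C16/C18 configuration of 29; the isopropenyl group and the electron-poor C6=C7 bond have no directing hydroxyl and do not react.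

Step 18
Reactants: 26 macrocyclic (15S,16R,18S)-epoxy alcohol
Product: 27 macrocyclic epoxy ketone (C15 ketone, C13 silyl ether)
Conditions: Dess–Martin periodinane, pyridine, CH2Cl2, 0 °C → rt
Reagents that add atoms: none
Why: Dess–Martin oxidation of the epoxy carbinol to the α,β-epoxy ketone. C15 is oxidised before the C13 silyl ether is removed, so that a free C13 hydroxyl never meets an epoxide next to a carbinol (an arrangement that closes to a tetrahydrofuran under acid) and no Payne rearrangement can occur.

Step 19
Reactants: 27 macrocyclic epoxy ketone (C15 ketone, C13 silyl ether)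
Product: 28 macrocyclic β-hydroxy ketone (C13 hydroxyl, C15 ketone)
Conditions: HF·pyridine, pyridine, THF, 0 °C → rt
Reagents that add atoms: none
Why: Fluoride-mediated cleavage of the secondary silyl ether under buffered conditions; the epoxide is now α to a ketone, which disfavours acid-induced opening at C16.

Step 20
Reactants: 28 macrocyclic β-hydroxy ketone (C13 hydroxyl, C15 ketone)
Product: 29 target CNP0108136.1
Conditions: Dess–Martin periodinane (small excess), CH2Cl2, 0 °C; aq. Na2S2O3/pH 7 phosphate work-up
Reagents that add atoms: none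
Why: Dess–Martin oxidation of the β-hydroxy ketone to the 1,3-diketone; a small excess of oxidant and a neutral work-up limit further oxidation at C14 and leave the now acidic C11–H alone, so the 11S configuration from step 9 is carried into 29.

## Compound list

1 | 5,6-dihydro-2H-pyran-2-one | O=C1C=CCCO1 | starting material
2 | isopropenylboronic acid pinacol ester | C=C(C)B1OC(C)(C)C(C)(C)O1 | starting material
3 | (S)-4-(prop-1-en-2-yl)tetrahydro-2H-pyran-2-one | O=C1C[C@@H](C(C)=C)CCO1 | intermediate
4 | (S)-5-hydroxy-N-methoxy-N-methyl-3-(prop-1-en-2-yl)pentanamide | CON(C)C(=O)C[C@@H](C(C)=C)CCO | intermediate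
5 | (S)-N-methoxy-N-methyl-5-oxo-3-(prop-1-en-2-yl)pentanamide | CON(C)C(=O)C[C@@H](C(C)=C)CC=O | intermediate
6 | (S,Z)-6-iodo-N-methoxy-N-methyl-3-(prop-1-en-2-yl)hept-5-enamide | CON(C)C(=O)C[C@@H](C(C)=C)C/C=C(\I)C | intermediate
7 | (S,Z)-6-iodo-3-(prop-1-en-2-yl)hept-5-enal | O=CC[C@@H](C(C)=C)C/C=C(\I)C | intermediate
8 | (R)-5-(hydroxymethyl)dihydrofuran-2(3H)-one | O=C1CC[C@H](CO)O1 | starting material
9 | (R)-5-oxotetrahydrofuran-2-carbaldehyde | O=C1CC[C@H](C=O)O1 | intermediate (not isolated)
10 | benzyl (E)-3-[(R)-5-oxotetrahydrofuran-2-yl]acrylate | O=C1CC[C@H](/C=C/C(=O)OCc2ccccc2)O1 | intermediate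
11 | 3-[(S)-5-oxotetrahydrofuran-2-yl]propanoic acid | O=C1CC[C@H](CCC(=O)O)O1 | intermediate
12 | (S)-5-{3-[(S)-4-benzyl-2-thioxothiazolidin-3-yl]-3-oxopropyl}dihydrofuran-2(3H)-one | O=C1CC[C@H](CCC(=O)N2C(=S)SC[C@@H]2Cc3ccccc3)O1 | intermediate
13 | 3-[(tert-butyldimethylsilyl)oxy]propanal | O=CCCO[Si](C)(C)C(C)(C)C | starting material
14 | trichlorotitanium (Z)-enolate of thioimide 12 | Cl[Ti](Cl)(Cl)O/C(=C\C[C@H]1CCC(=O)O1)N2C(=S)SC[C@@H]2Cc3ccccc3 | intermediate (not isolated)
15 | (R)-5-{(2S,3R)-2-[(S)-4-benzyl-2-thioxothiazolidine-3-carbonyl]-5-[(tert-butyldimethylsilyl)oxy]-3-hydroxypentyl}dihydrofuran-2(3H)-one (11S,13R in skeleton numbering) | CC(C)(C)[Si](C)(C)OCC[C@@H](O)[C@@H](C(=O)N2C(=S)SC[C@@H]2Cc3ccccc3)C[C@H]1CCC(=O)O1 | intermediate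
16 | methyl (2S,3R)-5-[(tert-butyldimethylsilyl)oxy]-3-hydroxy-2-{[(R)-5-oxotetrahydrofuran-2-yl]methyl}pentanoate | CC(C)(C)[Si](C)(C)OCC[C@@H](O)[C@@H](C(=O)OC)C[C@H]1CCC(=O)O1 | intermediate
17 | methyl (2S,3R)-3,5-bis[(tert-butyldimethylsilyl)oxy]-2-{[(R)-5-oxotetrahydrofuran-2-yl]methyl}pentanoate | CC(C)(C)[Si](C)(C)OCC[C@@H](O[Si](C)(C)C(C)(C)C)[C@@H](C(=O)OC)C[C@H]1CCC(=O)O1 | intermediate
18 | lithium enolate of 17 at the lactone (C7=C20–OLi) | CC(C)(C)[Si](C)(C)OCC[C@@H](O[Si](C)(C)C(C)(C)C)[C@@H](C(=O)OC)C[C@H]1CC=C(O[Li])O1 | intermediate (not isolated)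
19 | β-hydroxy lactone: 17 carrying at C7 the (3S,5Z)-1-hydroxy-6-iodo-3-(prop-1-en-2-yl)hept-5-en-1-yl group; C6 and C7 as epimer mixtures, all other centres as in 7 and 17 | CC(C)(C)[Si](C)(C)OCC[C@@H](O[Si](C)(C)C(C)(C)C)[C@@H](C(=O)OC)C[C@H]1CC(C(O)C[C@@H](C(C)=C)C/C=C(\I)C)C(=O)O1 | intermediate
20 | C6 methanesulfonate of 19 | CC(C)(C)[Si](C)(C)OCC[C@@H](O[Si](C)(C)C(C)(C)C)[C@@H](C(=O)OC)C[C@H]1CC(C(OS(C)(=O)=O)C[C@@H](C(C)=C)C/C=C(\I)C)C(=O)O1 | intermediate (not isolated)
21 | methyl (2S,3R)-3,5-bis[(tert-butyldimethylsilyl)oxy]-2-({(2S,4E)-4-[(3R,5Z)-6-iodo-3-(prop-1-en-2-yl)hept-5-en-1-ylidene]-5-oxotetrahydrofuran-2-yl}methyl)pentanoate | CC(C)(C)[Si](C)(C)OCC[C@@H](O[Si](C)(C)C(C)(C)C)[C@@H](C(=O)OC)C[C@H]1C/C(=C\C[C@@H](C(C)=C)C/C=C(\I)C)C(=O)O1 | intermediate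
22 | methyl (2S,3R)-3-[(tert-butyldimethylsilyl)oxy]-5-hydroxy-2-({(2S,4E)-4-[(3R,5Z)-6-iodo-3-(prop-1-en-2-yl)hept-5-en-1-ylidene]-5-oxotetrahydrofuran-2-yl}methyl)pentanoate | OCC[C@@H](O[Si](C)(C)C(C)(C)C)[C@@H](C(=O)OC)C[C@H]1C/C(=C\C[C@@H](C(C)=C)C/C=C(\I)C)C(=O)O1 | intermediate
23 | methyl (2S,3R)-3-[(tert-butyldimethylsilyl)oxy]-5-oxo-2-({(2S,4E)-4-[(3R,5Z)-6-iodo-3-(prop-1-en-2-yl)hept-5-en-1-ylidene]-5-oxotetrahydrofuran-2-yl}methyl)pentanoate (C15 aldehyde, C16 Z-iodide) | O=CC[C@@H](O[Si](C)(C)C(C)(C)C)[C@@H](C(=O)OC)C[C@H]1C/C(=C\C[C@@H](C(C)=C)C/C=C(\I)C)C(=O)O1 | intermediate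
24 | alkenylchromium dichloride from 23 (CrCl2 in place of iodine at C16, Z geometry kept) | O=CC[C@@H](O[Si](C)(C)C(C)(C)C)[C@@H](C(=O)OC)C[C@H]1C/C(=C\C[C@@H](C(C)=C)C/C=C(\[Cr](Cl)Cl)C)C(=O)O1 | intermediate (not isolated)
25 | macrocyclic allylic alcohol (4S,9S,11S,13R,15S; 6E,16Z): 14-membered ring C4–C19 bridged by the C20 lactone on C7/C9, isopropenyl at C4, CO2Me at C11, silyl ether at C13, hydroxyl at C15, methyl at C16 | C=C(C)[C@@H]1C/C=C2\C[C@H](C[C@H](C(=O)OC)[C@H](O[Si](C)(C)C(C)(C)C)C[C@H](O)/C(C)=C\C1)OC2=O | intermediate
26 | macrocyclic epoxy alcohol (4R,9S,11S,13R,15S,16R,18S; 6E): 25 with the C16–C18 cis-epoxide on the hydroxyl face | C=C(C)[C@@H]1C/C=C2\C[C@H](C[C@H](C(=O)OC)[C@H](O[Si](C)(C)C(C)(C)C)C[C@H](O)[C@@]3(C)O[C@H]3C1)OC2=O | intermediate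
27 | macrocyclic epoxy ketone (4R,9S,11S,13R,16S,18S; 6E): C15 ketone, C13 silyl ether | C=C(C)[C@@H]1C/C=C2\C[C@H](C[C@H](C(=O)OC)[C@H](O[Si](C)(C)C(C)(C)C)CC(=O)[C@@]3(C)O[C@H]3C1)OC2=O | intermediate
28 | macrocyclic β-hydroxy ketone (4R,9S,11S,13R,16S,18S; 6E): C13 hydroxyl, C15 ketone | C=C(C)[C@@H]1C/C=C2\C[C@H](C[C@H](C(=O)OC)[C@H](O)CC(=O)[C@@]3(C)O[C@H]3C1)OC2=O | intermediate
29 | CNP0108136.1 (4R,9S,11S,16S,18S; 6E) | C=C(C)[C@@H]1C/C=C2\C[C@H](C[C@H](C(=O)OC)C(=O)CC(=O)[C@@]3(C)O[C@H]3C1)OC2=O | target

(The CIP letter at C4 and C9 changes along the route with the substituent priorities; neither centre is touched after it is set.)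

## Step count and least certain steps

Total: 20 steps. Longest linear sequence: 15 steps (8 to 29, steps 6–20). The second branch (1 to 7, steps 1–5) joins in step 12.

**Step 16 (key step).** The most likely failure is low or reversed facial selectivity at C15, because only the conformation of a flexible 14-membered transition state decides which aldehyde face is attacked. Intermolecular coupling is the second concern and is met by dilution. The fallback sets out from 23 and returns to 25. The cyclisation is run as before, and the mixture of 25 and its C15 epimer, the (15R)-allylic alcohol F1, is oxidised with Dess–Martin periodinane to the macrocyclic enone F2. Corey–Bakshi–Shibata reduction of F2 with (R)-2-methyl-CBS-oxazaborolidine and catecholborane in toluene at −78 °C should then give 25 under reagent control, the 2-methylalkenyl group acting as the large substituent. Catecholborane is chosen because free BH3 would hydroborate the isopropenyl group.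

**Step 12.** The deprotonation may not be fully selective for C7: removal of C11–H would lead to loss of silyloxide from C13 or to epimerisation, and the C7 enolate may attack the C12 ester in a Claisen closure if it is kept too long. The fallback sets out from acid 11 and returns to 21; it makes the alkylidene lactone before any second ester exists. Two equivalents of LiN(iPr)2 convert 11 into the carboxylate–lactone enolate (the carboxylate α-hydrogens are far less acidic), which adds to 7 to give hydroxy acid F3. Dehydration (MsCl, Et3N, then DBU, aqueous work-up) gives alkylidene lactone acid F4. Coupling with the auxiliary (EDC·HCl, DMAP) gives thioimide F5, the titanium aldol with 13 gives aldol adduct F6, methanolysis with imidazole gives hydroxy ester F7, and silylation with tBuMe2SiOTf and 2,6-lutidine gives 21.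

**Step 17.** The oxygen may be delivered to the wrong alkene face if the ring does not allow the conformer with least A(1,3) strain, or if the C16 methyl steers the vanadium ester into another rotamer. Because C15 is oxidised afterwards, its configuration can be chosen to suit the epoxidation. The fallback sets out from 25 and returns to 27. Compound 25 is oxidised to enone F2, which is reduced with (S)-2-methyl-CBS-oxazaborolidine and catecholborane to the (15R)-allylic alcohol F1. Epoxidation of F1 under the same VO(acac)2/tBuOOH conditions gives the (15R)-epoxy alcohol F8, and Dess–Martin oxidation of F8 gives 27.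

**Step 19.** During desilylation the liberated C13 hydroxyl may attack the epoxide under acid, or the β-hydroxy ketone may dehydrate. The fallback sets out from 25 and returns to 29; the silyl group is removed before the epoxide exists. HF·pyridine converts 25 into the macrocyclic diol F9. Its allylic C15 hydroxyl, which reacts much faster than the remote C13 hydroxyl, directs the VO(acac)2/tBuOOH epoxidation to the epoxy diol F10. Oxidation of both carbinols with excess Dess–Martin periodinane gives 29.

**Step 4.** The α-iodo ylide is thermally fragile, so loss of iodine and erosion of the Z geometry during olefination are the likely problems. The fallback sets out from 5 and returns to 6. Ramirez olefination (CBr4, PPh3, CH2Cl2, 0 °C) gives the 1,1-dibromoalkene F11. Palladium-catalysed Negishi coupling with MeZnCl and PdCl2(DPEphos) replaces selectively the bromine trans to the chain and gives the (Z)-alkenyl bromide F12. Copper-catalysed halide exchange (CuI, NaI, N,N'-dimethylethylenediamine, dioxane, heat) with retention of geometry gives 6.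

## Further compounds

F1 | step 16 | (15R)-epimer of macrocyclic allylic alcohol 25 (4S,9S,11S,13R,15R; 6E,16Z) | C=C(C)[C@@H]1C/C=C2\C[C@H](C[C@H](C(=O)OC)[C@H](O[Si](C)(C)C(C)(C)C)C[C@@H](O)/C(C)=C\C1)OC2=O
F2 | step 16 | macrocyclic enone: C15 ketone conjugated with the Z C16=C18 alkene, C13 silyl ether (4S,9S,11S,13R) | C=C(C)[C@@H]1C/C=C2\C[C@H](C[C@H](C(=O)OC)[C@H](O[Si](C)(C)C(C)(C)C)CC(=O)/C(C)=C\C1)OC2=O
F3 | step 12 | 3-{(2S)-4-[(3S,5Z)-1-hydroxy-6-iodo-3-(prop-1-en-2-yl)hept-5-en-1-yl]-5-oxotetrahydrofuran-2-yl}propanoic acid (C6/C7 epimer mixture) | O=C(O)CC[C@H]1CC(C(O)C[C@@H](C(C)=C)C/C=C(\I)C)C(=O)O1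
F4 | step 12 | 3-{(2S,4E)-4-[(3R,5Z)-6-iodo-3-(prop-1-en-2-yl)hept-5-en-1-ylidene]-5-oxotetrahydrofuran-2-yl}propanoic acid | O=C(O)CC[C@H]1C/C(=C\C[C@@H](C(C)=C)C/C=C(\I)C)C(=O)O1
F5 | step 12 | N-acyl (S)-4-benzylthiazolidine-2-thione of acid F4 | O=C(CC[C@H]1C/C(=C\C[C@@H](C(C)=C)C/C=C(\I)C)C(=O)O1)N2C(=S)SC[C@@H]2Cc3ccccc3
F6 | step 12 | Evans-syn aldol adduct of F5 with 13 (11S,13R; thioimide at C12, hydroxyl at C13, silyl ether at C15) | CC(C)(C)[Si](C)(C)OCC[C@@H](O)[C@@H](C(=O)N2C(=S)SC[C@@H]2Cc3ccccc3)C[C@H]1C/C(=C\C[C@@H](C(C)=C)C/C=C(\I)C)C(=O)O1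
F7 | step 12 | methyl (2S,3R)-5-[(tert-butyldimethylsilyl)oxy]-3-hydroxy-2-({(2S,4E)-4-[(3R,5Z)-6-iodo-3-(prop-1-en-2-yl)hept-5-en-1-ylidene]-5-oxotetrahydrofuran-2-yl}methyl)pentanoate | CC(C)(C)[Si](C)(C)OCC[C@@H](O)[C@@H](C(=O)OC)C[C@H]1C/C(=C\C[C@@H](C(C)=C)C/C=C(\I)C)C(=O)O1
F8 | step 17 | (15R)-epoxy alcohol, C15 epimer of 26 (4R,9S,11S,13R,15R,16R,18S) | C=C(C)[C@@H]1C/C=C2\C[C@H](C[C@H](C(=O)OC)[C@H](O[Si](C)(C)C(C)(C)C)C[C@@H](O)[C@@]3(C)O[C@H]3C1)OC2=O
F9 | step 19 | macrocyclic diol: 25 without the silyl group (4S,9S,11S,13R,15S; 6E,16Z) | C=C(C)[C@@H]1C/C=C2\C[C@H](C[C@H](C(=O)OC)[C@H](O)C[C@H](O)/C(C)=C\C1)OC2=O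
F10 | step 19 | macrocyclic epoxy diol (4R,9S,11S,13R,15S,16R,18S) | C=C(C)[C@@H]1C/C=C2\C[C@H](C[C@H](C(=O)OC)[C@H](O)C[C@H](O)[C@@]3(C)O[C@H]3C1)OC2=O
F11 | step 4 | (S)-6,6-dibromo-N-methoxy-N-methyl-3-(prop-1-en-2-yl)hex-5-enamide | CON(C)C(=O)C[C@@H](C(C)=C)CC=C(Br)Br
F12 | step 4 | (S,Z)-6-bromo-N-methoxy-N-methyl-3-(prop-1-en-2-yl)hept-5-enamide | CON(C)C(=O)C[C@@H](C(C)=C)C/C=C(\Br)C
A1 | alternative 1 | E-alkylidene lactone C10 carboxylic acid carrying the C16 epoxy ester | COC(=O)[C@@]1(C)O[C@H]1C[C@H](C(C)=C)C/C=C2\C[C@H](C(=O)O)OC2=O
A2 | alternative 2 | macrocyclic 3,5-disubstituted isoxazole (isoxazolophane) | C=C(C)[C@@H]1C/C=C2\C[C@H](C[C@H](C(=O)OC)c3cc(on3)[C@@]4(C)O[C@H]4C1)OC2=O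
A3 | alternative 3 | macrocyclic β-keto ester with C15 silyl ether and C16–C18 epoxide | C=C(C)[C@@H]1C/C=C2\C[C@H](C[C@H](C(=O)OC)C(=O)C[C@H](O[Si](C)(C)C(C)(C)C)[C@@]3(C)O[C@H]3C1)OC2=O
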